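The route disconnects both carbon substituents of the C2–C3 unit of the dihydrofuran ring (ring B): C2 carries O1 and C1' of the cyclohexene (ring C), C3 carries C3a of the arene (ring A) and the CH2OH group. A palladium-catalysed conjunctive coupling joins three fragments in one operation. It forms C2–C1' and C3–C3a by anti addition across an E-alkenylboron unit and sets both stereocentres, with boron left on C2 as a stereodefined placeholder for O1. Its precursor is the ate complex from an acetonide-protected cyclohexenylboronic ester (bulky mac diol on boron) and (E)-3-silyloxypropenyllithium, intercepted by a silyl-protected bromophenol.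

Key step: step 12

Remarks on the chemistry:
- Locants C2, C3, C3a, C7a (rings A and B) and C1'–C6' (ring C) are those of the target and are kept for all intermediates.
- TBS = tert-butyldimethylsilyl; B(mac) = boronic ester of cis-1,2-dimethyl-1,2-dihydroacenaphthylene-1,2-diol.
- Assumption: the (Rp,Rp) antipode of the ferrocenyl bisphosphine is taken to select the alkene face that leads to (2S,3R); if a model run shows the opposite sense, the mirror-image ligand is used.

Step 1
Reactants: 1 2,3-O-isopropylidene-D-erythronolactone
Product: 2 2,3-O-isopropylidene-D-erythrose (lactol as anomer mixture)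
Conditions: i-Bu2AlH, CH2Cl2, −78 °C; aq. potassium sodium tartrate
Reagents that add atoms: none
Why: Partial reduction of a lactone by i-Bu2AlH stops at the aluminium hemiacetal at −78 °C and gives the lactol on work-up, with neither acetonide-bearing stereocentre touched.

Step 2
Reactants: 2 2,3-O-isopropylidene-D-erythrose
Product: 3 [(4R,5S)-2,2-dimethyl-5-vinyl-1,3-dioxolan-4-yl]methanol
Conditions: Ph3PCH3Br, KOt-Bu, THF, 0 °C → reflux
Reagents that add atoms: methyltriphenylphosphonium bromide, C[P+](c1ccccc1)(c1ccccc1)c1ccccc1.[Br-]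
Why: Wittig methylenation of the hydroxy aldehyde in equilibrium with the lactol (excess ylide, since the hydroxyl consumes one equivalent) installs the vinyl group that becomes C2' and leaves the cis-diol centres (later C3' and C4') unchanged.

Step 3
Reactants: 3 [(4R,5S)-2,2-dimethyl-5-vinyl-1,3-dioxolan-4-yl]methanol, 4 1-(trimethylsilyl)propyne
Product: 7 (4R,5S)-4-(but-3-yn-1-yl)-2,2-dimethyl-5-vinyl-1,3-dioxolane, via triflate 5 (not isolated), via silylalkyne 6 (not isolated)
Conditions: Tf2O, 2,6-lutidine, CH2Cl2, −78 °C (crude triflate after cold aqueous wash); 4, n-BuLi, THF, −78 → 0 °C; then MeOH, K2CO3 (cat.), rt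
Reagents that add atoms: none
Why: Sulfonylation gives a primary triflate that undergoes SN2 alkylation at the propargylic carbon of lithiated 1-(trimethylsilyl)propyne (forming C5'–C6'), and base-catalysed methanolysis of the alkynyl C–Si bond then frees the terminal alkyne, all remote from the two stereocentres.

Step 4
Reactants: 7 (4R,5S)-4-(but-3-yn-1-yl)-2,2-dimethyl-5-vinyl-1,3-dioxolane
Product: 8 pinacol 4-[(4R,5S)-2,2-dimethyl-5-vinyl-1,3-dioxolan-4-yl]but-1-en-2-ylboronate
Conditions: (SIMes)CuCl (5 mol %; SIMes = 1,3-dimesitylimidazolidin-2-ylidene), NaOt-Bu (10 mol %), B2pin2, MeOH, THF, −50 → −15 °C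
Reagents that add atoms: bis(pinacolato)diboron, CC1(C)OB(OC1(C)C)B1OC(C)(C)C(C)(C)O1
Why: Copper-catalysed protoboration of a terminal alkyne with an N-aryl NHC ligand is a known Markovnikov-selective formal hydroboration in which the Cu–Bpin species adds syn with boron on the internal carbon and methanol protonates the alkenylcopper, while the isolated vinyl group is far less reactive.

Step 5
Reactants: 8 pinacol 4-[(4R,5S)-2,2-dimethyl-5-vinyl-1,3-dioxolan-4-yl]but-1-en-2-ylboronate
Product: 9 pinacol (3aS,7aR)-2,2-dimethyl-3a,6,7,7a-tetrahydro-1,3-benzodioxol-5-ylboronate (ring C with boron on C1')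
Conditions: second-generation Grubbs catalyst (5 mol %), CH2Cl2 (0.01 M), 40 °C
Reagents that add atoms: none
Why: Ring-closing metathesis between the terminal vinyl group and the 1,1-disubstituted alkenylboronate closes the six-membered ring C with loss of ethylene, a known route to cyclic alkenylboronates, and the cis-fused acetonide holds the two alkenes within reach.

Step 6
Reactants: 10 acenaphthoquinone (acenaphthylene-1,2-dione)
Product: 11 cis-1,2-dimethyl-1,2-dihydroacenaphthylene-1,2-diol (mac diol; meso)
Conditions: AlMe3, toluene, 0 °C → rt; aq. HCl; recrystallisation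
Reagents that add atoms: trimethylaluminium, C[Al](C)C
Why: Double 1,2-addition of methyl groups from AlMe3 to the 1,2-diketone gives the tertiary diol, the cis (meso) isomer being the one needed because only it can span a boron atom, and any trans isomer is removed by crystallisation.

Step 7
Reactants: 9 pinacol (3aS,7aR)-2,2-dimethyl-3a,6,7,7a-tetrahydro-1,3-benzodioxol-5-ylboronate, 11 cis-1,2-dimethyl-1,2-dihydroacenaphthylene-1,2-diol
Product: 13 mac ester of (3aS,7aR)-2,2-dimethyl-3a,6,7,7a-tetrahydro-1,3-benzodioxol-5-ylboronic acid, via boronic acid 12 (not isolated)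
Conditions: NaIO4, NH4OAc, acetone/H2O, rt (crude acid after extraction); 11, MgSO4, CH2Cl2, rt
Reagents that add atoms: none
Why: Periodate cleaves the pinacol unit oxidatively to release the boronic acid, which condenses with the cis-diol under dehydrating conditions (boronic ester exchange) to give the hindered ester that disfavours direct transmetallation in the coupling.

Step 8
Reactants: 14 3-(4-hydroxy-3-methoxyphenyl)propan-1-ol (dihydroconiferyl alcohol)
Product: 15 2-bromo-4-(3-hydroxypropyl)-6-methoxyphenol
Conditions: NBS, MeCN, 0 °C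
Reagents that add atoms: N-bromosuccinimide, BrN1C(=O)CCC1=O
Why: Electrophilic aromatic bromination is directed by the free phenol to its only open ortho position (the future C3a), the para position being blocked by the side chain.

Step 9
Reactants: 15 2-bromo-4-(3-hydroxypropyl)-6-methoxyphenol
Product: 16 tert-butyl{2-bromo-4-[3-(tert-butyldimethylsilyloxy)propyl]-6-methoxyphenoxy}dimethylsilane
Conditions: TBSCl, imidazole, DMF, rt
Reagents that add atoms: tert-butyldimethylsilyl chloride, CC(C)(C)[Si](C)(C)Cl
Why: Standard silylation with TBSCl/imidazole protects both the phenol and the primary alcohol, and the aryl silyl ether can later be removed selectively.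

Step 10
Reactants: 17 propargyl alcohol
Product: 18 (E)-3-(tributylstannyl)prop-2-en-1-ol
Conditions: Bu3SnH, AIBN (cat.), neat, 80 °C; chromatography
Reagents that add atoms: tributyltin hydride, CCCC[SnH](CCCC)CCCC
Why: Radical hydrostannation adds the stannyl radical to the terminal alkyne carbon and, being reversible, funnels material to the E-β-stannyl allylic alcohol, which is separated from the minor Z and α isomers by chromatography.

Step 11
Reactants: 18 (E)-3-(tributylstannyl)prop-2-en-1-ol
Product: 19 (E)-tert-butyldimethyl{[3-(tributylstannyl)prop-2-en-1-yl]oxy}silane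
Conditions: TBSCl, imidazole, CH2Cl2, rt
Reagents that add atoms: tert-butyldimethylsilyl chloride, CC(C)(C)[Si](C)(C)Cl
Why: Silylation of the primary allylic alcohol with TBSCl/imidazole leaves the alkenyl C–Sn bond and the E geometry untouched.

Step 12
Reactants: 19 (E)-tert-butyldimethyl{[3-(tributylstannyl)prop-2-en-1-yl]oxy}silane, 13 mac ester of the ring C boronic acid, 16 aryl bromide with both hydroxyls as TBS ethers
Product: 22 secondary allylic mac boronate in which C3 (R) carries the ring A aryl group and CH2OTBS while C2 (S) carries boron and C1' of the ring C acetonide, via alkenyllithium 20 (not isolated), via ate complex 21 (not isolated)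
Conditions: 19, n-BuLi, THF, −78 °C; 13, −78 °C → rt; then Pd(OAc)2 (3 mol %), (Rp,Rp)-MandyPhos [a 1,1'-bis(diarylphosphino)-2,2'-bis(α-dimethylaminobenzyl)ferrocene] (3.6 mol %), NaOTf, 16, THF, 60 °C
Reagents that add atoms: none
Why: Proposed new method: the ate complex 21 carries two alkenyl groups, and the cationic divalent arylpalladium species formed from 16 by oxidative addition and bromide abstraction (NaOTf) should bind the open-chain E-disubstituted alkene, whereupon the cyclohexenyl group shifts from boron to C2 anti to palladium (forming C2–C1') and C–C reductive elimination with retention places the aryl ring on C3 (forming C3–C3a). The closest known reaction type is the enantioselective palladium-catalysed conjunctive cross-coupling, established for bis(alkenyl) ate complexes with an unsubstituted vinyl acceptor and for β-substituted alkenyl ate complexes of the mac diol with alkyl or aryl migrating groups; combining a β-substituted acceptor with an alkenyl migrating group is the untested part. No ring is closed. C2 and C3 are created together: their relative configuration follows from the stereospecific anti addition across the E alkene, and the absolute sense is chosen by the chiral bisphosphine, which selects the alkene face independently of the remote acetonide centres. The step needs the 1,2-shift to outrun direct transfer of an alkenyl group to palladium, which the bulky mac diol on boron and the halide-free alkenyllithium (tin–lithium exchange) are meant to secure, and it needs activation of the open-chain alkene, secured because migration onto the ring carbon C1' would have to build a quaternary centre.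

Step 13
Reactants: 22 secondary allylic mac boronate
Product: 23 secondary allylic alcohol (2S,3R) with OH on C2 in place of boron
Conditions: NaBO3·4H2O, THF/H2O (1:1), rt
Reagents that add atoms: sodium perborate tetrahydrate, [Na+].[O-]OB=O.O.O.O.O
Why: Peroxide oxidation of the secondary allylic boronic ester proceeds by 1,2-shift of C2 from boron to oxygen with retention and without allylic transposition, and the mildly basic perborate spares the aryl silyl ether.

Step 14
Reactants: 23 secondary allylic alcohol
Product: 24 methyl carbonate of the C2 alcohol (2S,3R)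
Conditions: ClCO2Me, pyridine, DMAP (cat.), CH2Cl2, 0 °C → rt
Reagents that add atoms: methyl chloroformate, COC(Cl)=O
Why: Acylation of the secondary allylic alcohol with methyl chloroformate under pyridine/DMAP catalysis gives the allylic carbonate needed for ionisation by palladium without affecting the C2 configuration.

Step 15
Reactants: 24 methyl carbonate
Product: 25 free phenol (C7a–OH) carrying the C2 methyl carbonate with both primary TBS ethers and the acetonide intact
Conditions: KHF2, MeOH, rt
Reagents that add atoms: none
Why: Bifluoride cleaves aryl silyl ethers selectively because phenoxide is the better leaving group at silicon, so the two alkyl silyl ethers, the acetonide and the carbonate should persist (chemoselective desilylation).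

Step 16
Reactants: 25 phenol carbonate
Product: 26 (2S,3R)-2,3-dihydrobenzofuran with ring B closed and both primary alcohols as TBS ethers and the ring C diol as acetonide
Conditions: Pd(PPh3)4 (5 mol %), THF, rt → 40 °C
Reagents that add atoms: none
Why: Intramolecular Tsuji–Trost allylic etherification in which zerovalent palladium ionises the carbonate with inversion and the phenoxide attacks the C2 terminus of the π-allyl complex anti to the metal (5-exo closure of ring B in preference to a seven-membered ring through C2'), so the double inversion carries the C2 configuration over with net retention and leaves the C2 and C3 substituents trans.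

Step 17
Reactants: 26 protected dihydrobenzofuran
Product: 27 target
Conditions: HCl (1 M aq), MeOH/THF, rt
Reagents that add atoms: none
Why: Acid-catalysed solvolysis removes both primary silyl ethers and hydrolyses the acetonide in one operation without touching the stereocentres (global deprotection).

Compound list
1 | 2,3-O-isopropylidene-D-erythronolactone, (3aR,6aR) | O=C1[C@H](OC2(C)C)[C@H](O2)CO1 | starting material
2 | 2,3-O-isopropylidene-D-erythrose (lactol, anomer mixture) | OC1[C@H](OC2(C)C)[C@H](O2)CO1 | intermediate
3 | [(4R,5S)-2,2-dimethyl-5-vinyl-1,3-dioxolan-4-yl]methanol | C=C[C@H](OC1(C)C)[C@H](O1)CO | intermediate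
4 | 1-(trimethylsilyl)propyne | CC#C[Si](C)(C)C | starting material
5 | [(4R,5S)-2,2-dimethyl-5-vinyl-1,3-dioxolan-4-yl]methyl triflate | C=C[C@H](OC1(C)C)[C@H](O1)COS(=O)(=O)C(F)(F)F | intermediate
6 | (4R,5S)-2,2-dimethyl-4-[4-(trimethylsilyl)but-3-yn-1-yl]-5-vinyl-1,3-dioxolane | C=C[C@H](OC1(C)C)[C@H](O1)CCC#C[Si](C)(C)C | intermediate
7 | (4R,5S)-4-(but-3-yn-1-yl)-2,2-dimethyl-5-vinyl-1,3-dioxolane | C=C[C@H](OC1(C)C)[C@H](O1)CCC#C | intermediate
8 | pinacol 4-[(4R,5S)-2,2-dimethyl-5-vinyl-1,3-dioxolan-4-yl]but-1-en-2-ylboronate | C=C[C@H](OC1(C)C)[C@H](O1)CCC(=C)B2OC(C)(C)C(C)(C)O2 | intermediate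
9 | pinacol (3aS,7aR)-2,2-dimethyl-3a,6,7,7a-tetrahydro-1,3-benzodioxol-5-ylboronate | CC1(C)OB(OC1(C)C)C1=C[C@H](OC2(C)C)[C@H](O2)CC1 | intermediate
10 | acenaphthoquinone | O=C1C(=O)c2cccc3cccc1c23 | starting material
11 | cis-1,2-dimethyl-1,2-dihydroacenaphthylene-1,2-diol (mac diol, meso) | C[C@@]1(O)c2cccc3cccc(c23)[C@]1(C)O | intermediate
12 | [(3aS,7aR)-2,2-dimethyl-3a,6,7,7a-tetrahydro-1,3-benzodioxol-5-yl]boronic acid | OB(O)C1=C[C@H](OC2(C)C)[C@H](O2)CC1 | intermediate
13 | mac ester of boronic acid 12 (cyclohexenyl B(mac), acetonide) | C1(=C[C@H](OC2(C)C)[C@H](O2)CC1)B3O[C@]4(C)c5cccc6cccc(c56)[C@]4(C)O3 | intermediate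
14 | 3-(4-hydroxy-3-methoxyphenyl)propan-1-ol | COc1cc(CCCO)ccc1O | starting material
15 | 2-bromo-4-(3-hydroxypropyl)-6-methoxyphenol | COc1cc(CCCO)cc(Br)c1O | intermediate
16 | tert-butyl{2-bromo-4-[3-(tert-butyldimethylsilyloxy)propyl]-6-methoxyphenoxy}dimethylsilane | COc1cc(CCCO[Si](C)(C)C(C)(C)C)cc(Br)c1O[Si](C)(C)C(C)(C)C | intermediate
17 | propargyl alcohol | C#CCO | starting material
18 | (E)-3-(tributylstannyl)prop-2-en-1-ol | CCCC[Sn](CCCC)(CCCC)/C=C/CO | intermediate
19 | (E)-tert-butyldimethyl{[3-(tributylstannyl)prop-2-en-1-yl]oxy}silane | CCCC[Sn](CCCC)(CCCC)/C=C/CO[Si](C)(C)C(C)(C)C | intermediate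
20 | (E)-3-(tert-butyldimethylsilyloxy)prop-1-enyllithium | [Li]/C=C/CO[Si](C)(C)C(C)(C)C | intermediate
21 | lithium bis(alkenyl) ate complex of 13 and 20 (boron not configurationally defined) | [Li+].CC(C)(C)[Si](C)(C)OC/C=C/[B-]1(O[C@]2(C)c3cccc4cccc(c34)[C@]2(C)O1)C5=C[C@H](OC6(C)C)[C@H](O6)CC5 | intermediate
22 | secondary allylic mac boronate, (2S,3R,3'S,4'R): aryl and CH2OTBS on C3, boron and ring C on C2 | COc1cc(CCCO[Si](C)(C)C(C)(C)C)cc(c1O[Si](C)(C)C(C)(C)C)[C@H](CO[Si](C)(C)C(C)(C)C)[C@H](B1O[C@]2(C)c3cccc4cccc(c34)[C@]2(C)O1)C5=C[C@H](OC6(C)C)[C@H](O6)CC5 | intermediate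
23 | secondary allylic alcohol, (2S,3R,3'S,4'R) | COc1cc(CCCO[Si](C)(C)C(C)(C)C)cc(c1O[Si](C)(C)C(C)(C)C)[C@H](CO[Si](C)(C)C(C)(C)C)[C@H](O)C2=C[C@H](OC3(C)C)[C@H](O3)CC2 | intermediate
24 | methyl carbonate of 23 | COc1cc(CCCO[Si](C)(C)C(C)(C)C)cc(c1O[Si](C)(C)C(C)(C)C)[C@H](CO[Si](C)(C)C(C)(C)C)[C@H](OC(=O)OC)C2=C[C@H](OC3(C)C)[C@H](O3)CC2 | intermediate
25 | phenol carbonate (aryl silyl ether removed) | COc1cc(CCCO[Si](C)(C)C(C)(C)C)cc(c1O)[C@H](CO[Si](C)(C)C(C)(C)C)[C@H](OC(=O)OC)C2=C[C@H](OC3(C)C)[C@H](O3)CC2 | intermediate
26 | (2S,3R)-dihydrobenzofuran, bis-TBS ether, acetonide | COc1cc(CCCO[Si](C)(C)C(C)(C)C)cc2c1O[C@H](C1=C[C@H](OC3(C)C)[C@H](O3)CC1)[C@H]2CO[Si](C)(C)C(C)(C)C | intermediate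
27 | (1R,2S)-4-[(2S,3R)-3-(hydroxymethyl)-5-(3-hydroxypropyl)-7-methoxy-2,3-dihydrobenzofuran-2-yl]cyclohex-3-ene-1,2-diol | COc1cc(CCCO)cc2c1O[C@H](C1=C[C@H](O)[C@H](O)CC1)[C@H]2CO | target

Total step count: 17. Longest linear sequence: 12 steps (steps 1–5, 7 and 12–17, from lactone 1).

Steps most likely to fail

1. Step 12 (Proposed new method). Three processes could drain the three-component product: direct transfer of one alkenyl group from boron to arylpalladium without the 1,2-shift, activation of the ring alkene in place of the open-chain one, and weak facial discrimination by the ligand. The fallback is a reagent-controlled carbamate lithiation–borylation, which is known chemistry. It sets out from 16 and 9 and comes back at 23.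
 - Palladium-catalysed arylation of diethyl malonate with 16 (Pd(dba)2, P(t-Bu)3, K3PO4, toluene, 70 °C) would give diethyl arylmalonate F1.
 - LiAlH4 reduction would give the prochiral 2-aryl-propane-1,3-diol F2.
 - Lipase-catalysed desymmetrising acetylation (vinyl acetate; the acylation or the diacetate-hydrolysis mode chosen to reach the needed antipode) would give monoacetate F3.
 - Silylation (TBSCl, imidazole) would give acetate silyl ether F4, and acetate removal with i-Bu2AlH at −78 °C primary alcohol F5.
 - N,N-Diisopropylcarbamoyl chloride/Et3N would give carbamate F6.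
 - Deprotonation of F6 with s-BuLi/(+)-sparteine (Et2O, −78 °C), addition of 9 and warming with MgBr2·OEt2 would induce the 1,2-shift of the cyclohexenyl group with inversion at carbon. This gives the pinacol analogue of 22, boronate F7, with C2 set by the diamine and C3 by the enzyme.
 - Oxidation as in step 13 returns to 23.

2. Step 4. Boron may be delivered to the terminal alkyne carbon; this regiochemical leakage gives a linear alkenylboronate that cannot close ring C. The fallback builds the 1,1-disubstituted alkenylboronate from a ketone. It sets out from 3 (through triflate 5) and comes back at 8.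
 - Alkylation of 5 with the lithium aza-enolate of acetone N,N-dimethylhydrazone (LiN(i-Pr)2, THF, −78 °C) would give hydrazone F8.
 - Hydrolysis with aqueous CuCl2 at pH 7 would give methyl ketone F9.
 - Kinetic deprotonation on the methyl side (KN(SiMe3)2, THF, −78 °C) and trapping with PhNTf2 would give the 2-triflyloxy-1-alkene F10.
 - Miyaura borylation (B2pin2, PdCl2(PPh3)2, PPh3, KOPh, toluene, 50 °C) returns to 8.

3. Step 16. Ionisation next to the trisubstituted ring alkene may be slow, the π-allyl intermediate may lose a β-hydrogen to give a triene, closure may occur at C2', or the configuration may erode through exchange between palladium centres. The fallback closes O1–C2 by two Mitsunobu inversions without a metal. It sets out from 23 and comes back at 26.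
 - Mitsunobu esterification of 23 (4-nitrobenzoic acid, PPh3, DIAD, toluene, 0 °C → rt) would give the C2-inverted ester F11.
 - K2CO3/MeOH would cleave both the ester and the aryl silyl ether to give the C2-epimeric phenol alcohol F12.
 - Intramolecular Mitsunobu etherification (PPh3, DIAD, THF, 0 °C) would displace the activated C2 hydroxyl by the phenol with a second inversion and return to 26.

Further compounds
F1 | step 12 | diethyl 2-{2-(tert-butyldimethylsilyloxy)-3-methoxy-5-[3-(tert-butyldimethylsilyloxy)propyl]phenyl}malonate | COc1cc(CCCO[Si](C)(C)C(C)(C)C)cc(c1O[Si](C)(C)C(C)(C)C)C(C(=O)OCC)C(=O)OCC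
F2 | step 12 | 2-aryl-propane-1,3-diol (aryl as in F1) | COc1cc(CCCO[Si](C)(C)C(C)(C)C)cc(c1O[Si](C)(C)C(C)(C)C)C(CO)CO
F3 | step 12 | enantioenriched monoacetate of F2 (centre configured as C3 of 23) | COc1cc(CCCO[Si](C)(C)C(C)(C)C)cc(c1O[Si](C)(C)C(C)(C)C)[C@H](CO)COC(C)=O
F4 | step 12 | TBS ether of monoacetate F3 | COc1cc(CCCO[Si](C)(C)C(C)(C)C)cc(c1O[Si](C)(C)C(C)(C)C)[C@H](CO[Si](C)(C)C(C)(C)C)COC(C)=O
F5 | step 12 | 2-aryl-3-(tert-butyldimethylsilyloxy)propan-1-ol (centre configured as C3 of 23) | COc1cc(CCCO[Si](C)(C)C(C)(C)C)cc(c1O[Si](C)(C)C(C)(C)C)[C@H](CO[Si](C)(C)C(C)(C)C)CO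
F6 | step 12 | N,N-diisopropylcarbamate of F5 | COc1cc(CCCO[Si](C)(C)C(C)(C)C)cc(c1O[Si](C)(C)C(C)(C)C)[C@H](CO[Si](C)(C)C(C)(C)C)COC(=O)N(C(C)C)C(C)C
F7 | step 12 | pinacol analogue of 22 (secondary allylic pinacol boronate, 2S,3R,3'S,4'R) | COc1cc(CCCO[Si](C)(C)C(C)(C)C)cc(c1O[Si](C)(C)C(C)(C)C)[C@H](CO[Si](C)(C)C(C)(C)C)[C@H](B1OC(C)(C)C(C)(C)O1)C2=C[C@H](OC3(C)C)[C@H](O3)CC2
F8 | step 4 | N,N-dimethylhydrazone of 4-[(4R,5S)-2,2-dimethyl-5-vinyl-1,3-dioxolan-4-yl]butan-2-one | C=C[C@H](OC1(C)C)[C@H](O1)CCC(C)=NN(C)C
F9 | step 4 | 4-[(4R,5S)-2,2-dimethyl-5-vinyl-1,3-dioxolan-4-yl]butan-2-one | C=C[C@H](OC1(C)C)[C@H](O1)CCC(C)=O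
F10 | step 4 | 4-[(4R,5S)-2,2-dimethyl-5-vinyl-1,3-dioxolan-4-yl]but-1-en-2-yl triflate | C=C[C@H](OC1(C)C)[C@H](O1)CCC(=C)OS(=O)(=O)C(F)(F)F
F11 | step 16 | C2-inverted 4-nitrobenzoate of 23 | COc1cc(CCCO[Si](C)(C)C(C)(C)C)cc(c1O[Si](C)(C)C(C)(C)C)[C@H](CO[Si](C)(C)C(C)(C)C)[C@@H](OC(=O)c2ccc(cc2)[N+](=O)[O-])C3=C[C@H](OC4(C)C)[C@H](O4)CC3
F12 | step 16 | C2-epimeric alcohol with free phenol | COc1cc(CCCO[Si](C)(C)C(C)(C)C)cc(c1O)[C@H](CO[Si](C)(C)C(C)(C)C)[C@@H](O)C2=C[C@H](OC3(C)C)[C@H](O3)CC2
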